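**Retrosynthetic overview**

1. Locants: unit 1 is the 5-hydroxy-7-methoxyflavone half (C2–C8a, ring B = C1'–C6'); unit 2 is the acacetin half (C2''–C8a''); the biaryl bond is C3'–C8''.
2. Feature: ring B of unit 1 is a phenol (C4'–OH) with C8'' ortho at C3' and the pyranone carbon C2 para at C1'. This is the pattern of an aromatised [4+2] adduct of a 4-aryl-1-methoxy-3-silyloxybutadiene and a propiolate, and C8'' sits ortho to O7'', so its carbon substituent can be delivered from O7'' by a Claisen shift.
3. Last ring: the pyranone (ring C) of unit 1 comes from acid 19 and acetophenone 20 by esterification, Baker–Venkataraman shift and cyclodehydration; ring A of unit 1 is bought in 20.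
4. Key disconnection: ring B of unit 1 comes from diene 13 and methyl propiolate 14 (bonds C2'–C3' and C1'–C6', then loss of methanol). The C3'–C8'' bond is the former allyl–arene bond, so no arene–arene coupling is needed.
5. Diene 13 comes from acacetin 1 by O-allylation, Claisen shift to C8'', benzylation, cleavage to the CH2CHO side chain, ynone formation, methanol addition and silylation. Ring order: the unit 2 rings are bought, then ring B of unit 1 (step 9), then ring C of unit 1 (step 14).

Key step: step 9

Remark (assumption): the target carries no stereodescriptor, so the C3'–C8'' axis is treated as not configurationally fixed and the route controls constitution only.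

**Route**

Step 1
Reactants: 1 acacetin (5,7-dihydroxy-4'-methoxyflavone); 2 allyl bromide
Product: 3 7-O-allylacacetin
Conditions: K2CO3 (1.2 equiv), DMF, rt
Reagents that add atoms: none
Why: Williamson etherification; the 7-OH is the more acidic, unchelated phenol, whereas the 5-OH is hydrogen-bonded to the C4 carbonyl, so monoalkylation at O7 is expected.

Step 2
Reactants: 3 7-O-allylacacetin
Product: 5 8-allylacacetin, via Claisen dienone 4 (not isolated)
Conditions: PhNEt2, 200 °C, Ar
Reagents that add atoms: none
Why: Aromatic Claisen rearrangement; the allyl group moves by a concerted [3,3]-sigmatropic shift from O7'' to the ortho carbon C8'', the site normally preferred by 7-allyloxychromones, and dienone 4 re-aromatises by tautomerisation.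

Step 3
Reactants: 5 8-allylacacetin
Product: 6 8-allyl-5,7-di-O-benzylacacetin
Conditions: BnBr (3 equiv), K2CO3 (4 equiv), Bu4NI (cat.), DMF, 70 °C
Reagents that add atoms: benzyl bromide, BrCc1ccccc1
Why: Williamson etherification of both phenols; excess halide and heating are needed for the hydrogen-bonded 5-OH.

Step 4
Reactants: 6 8-allyl-5,7-di-O-benzylacacetin
Product: 8 (5,7-di-O-benzylacacetin-8-yl)acetaldehyde, via vicinal diol 7 (not isolated)
Conditions: OsO4 (2 mol%), NaIO4 (4 equiv), 2,6-lutidine (2 equiv), dioxane/H2O 3:1, rt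
Reagents that add atoms: osmium tetroxide, O=[Os](=O)(=O)=O; sodium periodate, [Na+].[O-]I(=O)(=O)=O
Why: Lemieux–Johnson oxidation; the terminal alkene should be dihydroxylated far faster than the electron-poor C2''=C3'' bond of the pyranone, and periodate cleaves diol 7 to the aldehyde while 2,6-lutidine limits over-oxidation.

Step 5
Reactants: 8 (5,7-di-O-benzylacacetin-8-yl)acetaldehyde; 9 ethynylmagnesium bromide (HC≡CMgBr)
Product: 10 1-(5,7-di-O-benzylacacetin-8-yl)but-3-yn-2-ol (racemic)
Conditions: HC≡CMgBr (1.3 equiv), THF, −78 → −20 °C; aq NH4Cl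
Reagents that add atoms: none
Why: Grignard 1,2-addition; at low temperature the aldehyde is much more electrophilic than the pyranone carbonyl (a vinylogous ester), and the new carbinol centre forms as a racemate that is erased by the oxidation in step 6.

Step 6
Reactants: 10 1-(5,7-di-O-benzylacacetin-8-yl)but-3-yn-2-ol
Product: 11 1-(5,7-di-O-benzylacacetin-8-yl)but-3-yn-2-one
Conditions: Dess–Martin periodinane (1.3 equiv), CH2Cl2, 0 °C → rt
Reagents that add atoms: none
Why: Dess–Martin oxidation of a secondary propargylic alcohol under near-neutral conditions, which should spare the sensitive terminal ynone.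

Step 7
Reactants: 11 1-(5,7-di-O-benzylacacetin-8-yl)but-3-yn-2-one
Product: 12 (E)-4-methoxy-1-(5,7-di-O-benzylacacetin-8-yl)but-3-en-2-one
Conditions: MeOH (5 equiv), DABCO (10 mol%), CH2Cl2, 0 °C → rt
Reagents that add atoms: methanol, CO
Why: Amine-catalysed oxa-Michael addition of methanol to the terminal ynone, which should give the thermodynamically preferred E β-methoxy enone.

Step 8
Reactants: 12 (E)-4-methoxy-1-(5,7-di-O-benzylacacetin-8-yl)but-3-en-2-one
Product: 13 (1E,3Z)-1-methoxy-3-(tert-butyldimethylsilyloxy)-4-(5,7-di-O-benzylacacetin-8-yl)buta-1,3-diene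
Conditions: TBSOTf (1.3 equiv), Et3N (2.5 equiv), Et2O, 0 °C → rt
Reagents that add atoms: tert-butyldimethylsilyl trifluoromethanesulfonate, CC(C)(C)[Si](C)(C)OS(=O)(=O)C(F)(F)F
Why: Soft enolisation and O-silylation; only the benzylic CH2 carries enolisable hydrogens, so the silyl dienol ether forms regiospecifically, and the Z isomer (flavonyl cis to the silyloxy group) is expected because it avoids allylic strain between the aryl and methoxyvinyl groups.

Step 9
Reactants: 13 the silyloxy diene; 14 methyl propiolate
Product: 16 methyl 4-(tert-butyldimethylsilyloxy)-3-(5,7-di-O-benzylacacetin-8-yl)benzoate, via cis-cyclohexa-1,4-diene cycloadduct 15 (not isolated)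
Conditions: 14 (5 equiv), toluene, 110 °C, sealed tube; then PPTS (0.1 equiv), rt
Reagents that add atoms: none
Why: Diene 13 is a 1-alkoxy-3-silyloxybutadiene whose largest HOMO coefficient lies on the flavonyl-bearing terminus, so in its s-cis form that carbon should bond to the β-carbon of 14 and the methoxy-bearing terminus to the α-carbon in a concerted, asynchronous, normal-electron-demand [4+2] cycloaddition; the closest known reaction type is the Diels–Alder addition and aromatisation of 1-alkoxy-3-silyloxybutadienes with propiolates to 4-hydroxybenzoates, here with a more hindered 4-substituent. Ring B is closed as a six-membered carbocycle in an intermolecular [4+2] mode, both ring bonds (C2'–C3' and C1'–C6') forming in the cycloaddition to give cyclohexa-1,4-diene 15. The allylic methoxy group at C6' and the doubly allylic hydrogen at C3' then leave as methanol (ionisation assisted by the silyl enol ether, then proton loss), which aromatises ring B and erases both sp3 centres, so no stereocentre needs control. The selectivity required is regiochemical (ester para and flavonyl ortho to the silyloxy group) and follows from the push–pull polarisation of diene and alkyne. The Z enol ether keeps the flavonyl group on the outside of the s-cis diene, and the dienophile can approach past the small ring-oxygen flank of the twisted C8'' substituent. The pyranone C2''=C3'' bond is a poor dienophile, and the benzyl and silyl ethers should tolerate neutral heating.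

Step 10
Reactants: 16 methyl 4-(tert-butyldimethylsilyloxy)-3-(5,7-di-O-benzylacacetin-8-yl)benzoate
Product: 18 methyl 4-(benzyloxy)-3-(5,7-di-O-benzylacacetin-8-yl)benzoate, via free phenol 17 (not isolated)
Conditions: CsF (2 equiv), BnBr (1.5 equiv), DMF, rt
Reagents that add atoms: benzyl bromide, BrCc1ccccc1
Why: One-pot fluoride desilylation and Williamson etherification; the cesium phenoxide of 17 is benzylated as it forms, exchanging the base-labile silyl ether for a benzyl ether that survives steps 11–14, and any 17 already formed in step 9 converges in the same operation.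

Step 11
Reactants: 18 methyl 4-(benzyloxy)-3-(5,7-di-O-benzylacacetin-8-yl)benzoate
Product: 19 4-(benzyloxy)-3-(5,7-di-O-benzylacacetin-8-yl)benzoic acid
Conditions: LiOH·H2O (5 equiv), THF/MeOH/H2O 3:1:1, 40 °C; then 1 M HCl to pH 3
Reagents that add atoms: lithium hydroxide, [Li+].[OH-]
Why: Saponification of an unhindered methyl benzoate by acyl–oxygen cleavage; mild hydroxide at this temperature should leave the pyranone ring and the benzyl ethers intact.

Step 12
Reactants: 19 the benzoic acid; 20 2',6'-dihydroxy-4'-methoxyacetophenone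
Product: 21 2-acetyl-3-hydroxy-5-methoxyphenyl 4-(benzyloxy)-3-(5,7-di-O-benzylacacetin-8-yl)benzoate
Conditions: DCC (1.2 equiv), DMAP (0.2 equiv), 20 (2 equiv), CH2Cl2, 0 °C → rt
Reagents that add atoms: none
Why: Steglich esterification; the two phenols of 20 are equivalent, and the excess of 20 should hold the acylation at the monoester.

Step 13
Reactants: 21 the aryl ester
Product: 22 1-(2,6-dihydroxy-4-methoxyphenyl)-3-[4-(benzyloxy)-3-(5,7-di-O-benzylacacetin-8-yl)phenyl]propane-1,3-dione
Conditions: LiN(SiMe3)2 (3.5 equiv), THF, −78 °C → rt; then aq HCl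
Reagents that add atoms: none
Why: Baker–Venkataraman rearrangement; the lithium enolate of the acetyl group attacks the neighbouring aryl ester through a six-membered transition state, and the O→C acyl shift gives the 1,3-diketone without a nucleophilic base that could open the pyranone of unit 2.

Step 14
Reactants: 22 the 1,3-diketone
Product: 23 4',5'',7''-tri-O-benzylputraflavone
Conditions: p-TsOH·H2O (0.2 equiv), toluene, 100 °C
Reagents that add atoms: none
Why: Acid-catalysed cyclodehydration; a phenol of the 2,6-dihydroxyaryl ketone adds to the distal carbonyl and water is lost, closing the pyranone (ring C) of unit 1, and because the two phenols are equivalent a single 5-hydroxy-7-methoxyflavone should result; early loss of the acid-labile 5''-O-benzyl group would be harmless because step 15 removes it.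

Step 15
Reactants: 23 4',5'',7''-tri-O-benzylputraflavone
Product: 24 putraflavone
Conditions: H2 (1 atm), Pd/C (10% palladium on carbon), THF/MeOH 1:1, rt
Reagents that add atoms: none
Why: Hydrogenolysis of the three aryl benzyl ethers; the aryl methyl ethers are inert, and the pyranone C=C bonds should survive if the reaction is stopped at full debenzylation.

**Compound list**

1 | acacetin (5,7-dihydroxy-4'-methoxyflavone) | COc1ccc(-c2cc(=O)c3c(O)cc(O)cc3o2)cc1 | starting material
2 | allyl bromide | C=CCBr | starting material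
3 | 7-O-allylacacetin (7-allyloxy-5-hydroxy-2-(4-methoxyphenyl)-4H-chromen-4-one) | COc1ccc(-c2cc(=O)c3c(O)cc(OCC=C)cc3o2)cc1 | intermediate
4 | Claisen dienone, 8-allyl-5-hydroxy-2-(4-methoxyphenyl)-8H-chromene-4,7-dione (racemic at C8, not isolated) | COc1ccc(cc1)C1=CC(=O)C2=C(O1)C(CC=C)C(=O)C=C2O | intermediate
5 | 8-allylacacetin (8-allyl-5,7-dihydroxy-2-(4-methoxyphenyl)-4H-chromen-4-one) | COc1ccc(-c2cc(=O)c3c(O)cc(O)c(CC=C)c3o2)cc1 | intermediate
6 | 8-allyl-5,7-di-O-benzylacacetin (8-allyl-5,7-bis(benzyloxy)-2-(4-methoxyphenyl)-4H-chromen-4-one) | COc1ccc(-c2cc(=O)c3c(OCc4ccccc4)cc(OCc4ccccc4)c(CC=C)c3o2)cc1 | intermediate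
7 | vicinal diol, 5,7-bis(benzyloxy)-8-(2,3-dihydroxypropyl)-2-(4-methoxyphenyl)-4H-chromen-4-one (racemic, not isolated) | COc1ccc(-c2cc(=O)c3c(OCc4ccccc4)cc(OCc4ccccc4)c(CC(O)CO)c3o2)cc1 | intermediate
8 | (5,7-di-O-benzylacacetin-8-yl)acetaldehyde | COc1ccc(-c2cc(=O)c3c(OCc4ccccc4)cc(OCc4ccccc4)c(CC=O)c3o2)cc1 | intermediate
9 | ethynylmagnesium bromide | C#C[Mg]Br | starting material
10 | 1-(5,7-di-O-benzylacacetin-8-yl)but-3-yn-2-ol (racemic) | COc1ccc(-c2cc(=O)c3c(OCc4ccccc4)cc(OCc4ccccc4)c(CC(O)C#C)c3o2)cc1 | intermediate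
11 | 1-(5,7-di-O-benzylacacetin-8-yl)but-3-yn-2-one | COc1ccc(-c2cc(=O)c3c(OCc4ccccc4)cc(OCc4ccccc4)c(CC(=O)C#C)c3o2)cc1 | intermediate
12 | (E)-4-methoxy-1-(5,7-di-O-benzylacacetin-8-yl)but-3-en-2-one | CO/C=C/C(=O)Cc1c(OCc2ccccc2)cc(OCc2ccccc2)c2c(=O)cc(-c3ccc(OC)cc3)oc12 | intermediate
13 | (1E,3Z)-1-methoxy-3-(tert-butyldimethylsilyloxy)-4-(5,7-di-O-benzylacacetin-8-yl)buta-1,3-diene (flavonyl cis to the silyloxy group) | CO/C=C/C(O[Si](C)(C)C(C)(C)C)=C/c1c(OCc2ccccc2)cc(OCc2ccccc2)c2c(=O)cc(-c3ccc(OC)cc3)oc12 | intermediate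
14 | methyl propiolate | C#CC(=O)OC | starting material
15 | methyl cis-3-(5,7-di-O-benzylacacetin-8-yl)-4-(tert-butyldimethylsilyloxy)-6-methoxycyclohexa-1,4-diene-1-carboxylate (racemic, relative configuration shown, not isolated) | CO[C@@H]1C=C(O[Si](C)(C)C(C)(C)C)[C@H](c2c(OCc3ccccc3)cc(OCc3ccccc3)c3c(=O)cc(-c4ccc(OC)cc4)oc23)C=C1C(=O)OC | intermediate
16 | methyl 4-(tert-butyldimethylsilyloxy)-3-(5,7-di-O-benzylacacetin-8-yl)benzoate | COC(=O)c1ccc(O[Si](C)(C)C(C)(C)C)c(-c2c(OCc3ccccc3)cc(OCc3ccccc3)c3c(=O)cc(-c4ccc(OC)cc4)oc23)c1 | intermediate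
17 | methyl 4-hydroxy-3-(5,7-di-O-benzylacacetin-8-yl)benzoate (formed as its cesium salt, not isolated) | COC(=O)c1ccc(O)c(-c2c(OCc3ccccc3)cc(OCc3ccccc3)c3c(=O)cc(-c4ccc(OC)cc4)oc23)c1 | intermediate
18 | methyl 4-(benzyloxy)-3-(5,7-di-O-benzylacacetin-8-yl)benzoate | COC(=O)c1ccc(OCc2ccccc2)c(-c2c(OCc3ccccc3)cc(OCc3ccccc3)c3c(=O)cc(-c4ccc(OC)cc4)oc23)c1 | intermediate
19 | 4-(benzyloxy)-3-(5,7-di-O-benzylacacetin-8-yl)benzoic acid | OC(=O)c1ccc(OCc2ccccc2)c(-c2c(OCc3ccccc3)cc(OCc3ccccc3)c3c(=O)cc(-c4ccc(OC)cc4)oc23)c1 | intermediate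
20 | 2',6'-dihydroxy-4'-methoxyacetophenone | CC(=O)c1c(O)cc(OC)cc1O | starting material
21 | 2-acetyl-3-hydroxy-5-methoxyphenyl 4-(benzyloxy)-3-(5,7-di-O-benzylacacetin-8-yl)benzoate | CC(=O)c1c(O)cc(OC)cc1OC(=O)c1ccc(OCc2ccccc2)c(-c2c(OCc3ccccc3)cc(OCc3ccccc3)c3c(=O)cc(-c4ccc(OC)cc4)oc23)c1 | intermediate
22 | 1-(2,6-dihydroxy-4-methoxyphenyl)-3-[4-(benzyloxy)-3-(5,7-di-O-benzylacacetin-8-yl)phenyl]propane-1,3-dione | COc1cc(O)c(C(=O)CC(=O)c2ccc(OCc3ccccc3)c(-c3c(OCc4ccccc4)cc(OCc4ccccc4)c4c(=O)cc(-c5ccc(OC)cc5)oc34)c2)c(O)c1 | intermediate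
23 | 4',5'',7''-tri-O-benzylputraflavone | COc1cc(O)c2c(=O)cc(-c3ccc(OCc4ccccc4)c(-c4c(OCc5ccccc5)cc(OCc5ccccc5)c5c(=O)cc(-c6ccc(OC)cc6)oc45)c3)oc2c1 | intermediate
24 | putraflavone | COc1ccc(-c2cc(=O)c3c(O)cc(O)c(-c4cc(-c5cc(=O)c6c(O)cc(OC)cc6o5)ccc4O)c3o2)cc1 | target

**Totals and risks**

Total step count: 15. Longest linear sequence: 15 steps (1 → 24).

Steps most likely to fail, in route order (step 9 carries the largest risk):

Step 2. The allyl shift may be partly misdirected to C6'', because the chelated 5''-hydroxyl can perturb the usual preference for C8'', and the two C-allyl isomers may be hard to separate. The fallback sets out from acacetin 1 and returns at 6; it places the C8'' substituent by electrophilic substitution and cross-coupling instead of a sigmatropic shift. Both hydroxyls of 1 are benzylated (BnBr, K2CO3, DMF, 70 °C) to 5,7-di-O-benzylacacetin F1. Iodination of the 5,7-dialkoxy ring A (I2, CF3CO2Ag, CH2Cl2, rt), which in 5,7-dialkoxyflavones is directed to C8, should give 8-iodo-5,7-di-O-benzylacacetin F2. Stille coupling of F2 with allyltributylstannane (Pd(PPh3)4, DMF, 90 °C) should then give 6.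

Step 5. The Grignard reagent may deprotonate the readily enolised arylacetaldehyde (returning aldehyde or aldol products) or attack the pyranone carbonyl in competition. The fallback sets out from aldehyde 8 and returns at ynone 11, which also makes step 6 unnecessary. Pinnick oxidation (NaClO2, NaH2PO4, 2-methyl-2-butene, t-BuOH/H2O) gives (5,7-di-O-benzylacacetin-8-yl)acetic acid F3. Amide coupling with MeNHOMe·HCl (EDC·HCl, HOBt, i-Pr2NEt, CH2Cl2) gives 2-(5,7-di-O-benzylacacetin-8-yl)-N-methoxy-N-methylacetamide F4, whose α-hydrogens are far less acidic. Acylation of HC≡CMgBr by F4 (THF, 0 °C, cold aq NaHSO4 quench) stops at the chelated tetrahedral intermediate and should release 11 on work-up.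

Step 9. The cycloaddition may be too slow, since the twisted, doubly ortho-substituted flavonyl group shields the reacting diene terminus; at the temperatures then required the silyl dienol ether may be hydrolysed or consumed by oligomerisation with the propiolate before the [4+2] event. The fallback sets out from acacetin 1 and returns at 18; it makes the C3'–C8'' bond by cross-coupling of two arenes. The flavone partner is 8-iodo-5,7-di-O-benzylacacetin F2, made from 1 by way of F1 as in the fallback to step 2. Commercial methyl 3-bromo-4-hydroxybenzoate is benzylated (BnBr, K2CO3, DMF) to methyl 4-(benzyloxy)-3-bromobenzoate F5. Miyaura borylation (bis(pinacolato)diboron, PdCl2(dppf), KOAc, dioxane, 90 °C) gives methyl 4-(benzyloxy)-3-(4,4,5,5-tetramethyl-1,3,2-dioxaborolan-2-yl)benzoate F6. Suzuki–Miyaura coupling of F6 with F2 (Pd(OAc)2, 2-dicyclohexylphosphino-2',6'-dimethoxybiphenyl, K3PO4, toluene/H2O, 100 °C) should give 18.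

**Further compounds**

F1 | step 2 | 5,7-di-O-benzylacacetin (5,7-bis(benzyloxy)-2-(4-methoxyphenyl)-4H-chromen-4-one) | COc1ccc(-c2cc(=O)c3c(OCc4ccccc4)cc(OCc4ccccc4)cc3o2)cc1
F2 | step 2 | 8-iodo-5,7-di-O-benzylacacetin | COc1ccc(-c2cc(=O)c3c(OCc4ccccc4)cc(OCc4ccccc4)c(I)c3o2)cc1
F3 | step 5 | (5,7-di-O-benzylacacetin-8-yl)acetic acid | COc1ccc(-c2cc(=O)c3c(OCc4ccccc4)cc(OCc4ccccc4)c(CC(=O)O)c3o2)cc1
F4 | step 5 | 2-(5,7-di-O-benzylacacetin-8-yl)-N-methoxy-N-methylacetamide | COc1ccc(-c2cc(=O)c3c(OCc4ccccc4)cc(OCc4ccccc4)c(CC(=O)N(C)OC)c3o2)cc1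
F5 | step 9 | methyl 4-(benzyloxy)-3-bromobenzoate | COC(=O)c1ccc(OCc2ccccc2)c(Br)c1
F6 | step 9 | methyl 4-(benzyloxy)-3-(4,4,5,5-tetramethyl-1,3,2-dioxaborolan-2-yl)benzoate | COC(=O)c1ccc(OCc2ccccc2)c(B2OC(C)(C)C(C)(C)O2)c1
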